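**Retrosynthetic overview**

1. Feature: ring B carries five oxygens and one C–H. With the ring A ether on C-1 and the C–H at C-2, the hydroxyls on C-3 and C-6 are para to each other and enclose the ring C ether oxygen on C-4 and the hydroxyl on C-5; C-3 to C-6 with their four oxygens map onto squaric acid, C-1 and C-2 onto a 1-aryloxyvinyl unit.
2. Target 29 ⇐ hydrogenolysis of nonabenzyl hydroquinone 28 ⇐ thermal ring expansion of cyclobutenone 25 (new bond C-2–C-3 of ring B).
3. 25 ⇐ mixed benzyl aryl squarate 13 + 1-aryloxyvinyllithium 24; 13 ⇐ squaric acid dichloride 11, benzyl alcohol and C–D phenol 9.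
4. 9 ⇐ Ullmann ether of ring D phenol 3 with ring C bromide 6, then Dakin oxidation; 24 ⇐ ring A phenol 17 via dichlorovinyl ether 19, ynol ether 22 and stannane 23.
5. Ring order: rings A, C and D are bought as arenes; ring B is the only ring made, in step 14.

Key step: step 14

Remark: the target has no stereocentre, so carbinol 25 is made and used as the racemate. Lithium alkoxides that exist only until the aqueous quench are not numbered apart from their protonated forms.

**Route**

Step 1
Reactants: 1 3,4,5-tris(benzyloxy)benzaldehyde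
Product: 3 3,4,5-tris(benzyloxy)phenol, via aryl formate 2 (not isolated)
Conditions: mCPBA, CH2Cl2, 0 °C to rt; then K2CO3, MeOH, rt
Reagents that add atoms: mCPBA, O=C(OO)c1cccc(Cl)c1
Why: Baeyer–Villiger (Dakin-type) oxidation of an electron-rich benzaldehyde proceeds by aryl migration to the formate, which methanolysis cleaves to the phenol.

Step 2
Reactants: 4 4-bromo-3,5-dimethoxybenzaldehyde
Product: 5 4-bromo-3,5-dihydroxybenzaldehyde
Conditions: BBr3, CH2Cl2, −78 °C to rt; then H2O
Reagents that add atoms: none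
Why: Lewis-acid cleavage of aryl methyl ethers by BBr3 (bromide attack at methyl) should leave the aldehyde and the aryl bromide intact after aqueous work-up.

Step 3
Reactants: 5 4-bromo-3,5-dihydroxybenzaldehyde
Product: 6 3,5-bis(benzyloxy)-4-bromobenzaldehyde
Conditions: BnBr, K2CO3, DMF, 50 °C
Reagents that add atoms: benzyl bromide, BrCc1ccccc1
Why: Williamson etherification of two unhindered phenoxides with a reactive benzylic halide.

Step 4
Reactants: 3 3,4,5-tris(benzyloxy)phenol; 6 3,5-bis(benzyloxy)-4-bromobenzaldehyde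
Product: 7 3,5-bis(benzyloxy)-4-[3,4,5-tris(benzyloxy)phenoxy]benzaldehyde
Conditions: CuI (10 mol %), N,N-dimethylglycine·HCl (30 mol %), Cs2CO3, 1,4-dioxane, 100 °C, argon
Reagents that add atoms: none
Why: Ullmann-type copper-catalysed C–O coupling, in which the para formyl group activates the bromide and the nucleophile is an unhindered electron-rich phenoxide, so the two small ortho alkoxy groups should be tolerated.

Step 5
Reactants: 7 3,5-bis(benzyloxy)-4-[3,4,5-tris(benzyloxy)phenoxy]benzaldehyde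
Product: 9 3,5-bis(benzyloxy)-4-[3,4,5-tris(benzyloxy)phenoxy]phenol, via diaryl ether formate 8 (not isolated)
Conditions: mCPBA, CH2Cl2, 0 °C to rt; then K2CO3, MeOH, rt
Reagents that add atoms: mCPBA, O=C(OO)c1cccc(Cl)c1
Why: Baeyer–Villiger (Dakin-type) oxidation, in which the para aryloxy donor favours aryl migration, followed by methanolysis of the formate, turns the formyl carbon position into the phenol oxygen that will link ring C to ring B.

Step 6
Reactants: 10 squaric acid
Product: 11 squaric acid dichloride (3,4-dichlorocyclobut-3-ene-1,2-dione)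
Conditions: (COCl)2, DMF (cat.), 1,2-dichloroethane, 50 °C
Reagents that add atoms: oxalyl chloride, O=C(Cl)C(=O)Cl
Why: Vilsmeier-type chlorination converts both vinylogous acid hydroxyls into vinylogous acid chlorides.

Step 7
Reactants: 11 squaric acid dichloride; 9 3,5-bis(benzyloxy)-4-[3,4,5-tris(benzyloxy)phenoxy]phenol
Product: 13 3-(benzyloxy)-4-{3,5-bis(benzyloxy)-4-[3,4,5-tris(benzyloxy)phenoxy]phenoxy}cyclobut-3-ene-1,2-dione, via benzyl chlorosquarate 12 (not isolated)
Conditions: BnOH (1 equiv), i-Pr2NEt, CH2Cl2, −78 °C; then 9, i-Pr2NEt, −78 to 0 °C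
Reagents that add atoms: benzyl alcohol, OCc1ccccc1
Why: Two successive addition–elimination substitutions at vinylogous acyl chloride carbons, with benzyl alcohol first because the alkoxy donor tempers the remaining chloride so that substitution stops after one, and the phenol last because the aryloxide, the better leaving group, then meets no alkoxide that could displace it.

Step 8
Reactants: 14 2,4,6-trihydroxybenzaldehyde
Product: 15 2,4,6-tris(benzyloxy)benzaldehyde
Conditions: BnBr, K2CO3, DMF, 60 °C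
Reagents that add atoms: benzyl bromide, BrCc1ccccc1
Why: Williamson etherification, in which the formyl group suppresses C-benzylation of the phloroglucinol ring and warming brings the two hydrogen-bonded ortho hydroxyls to full conversion.

Step 9
Reactants: 15 2,4,6-tris(benzyloxy)benzaldehyde
Product: 17 2,4,6-tris(benzyloxy)phenol, via aryl formate 16 (not isolated)
Conditions: mCPBA, CH2Cl2, 0 °C to rt; then K2CO3, MeOH, rt
Reagents that add atoms: mCPBA, O=C(OO)c1cccc(Cl)c1
Why: Baeyer–Villiger (Dakin-type) oxidation of a 2,4,6-trialkoxybenzaldehyde is especially easy because the migrating ring is strongly electron-rich, and methanolysis frees the phenol.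

Step 10
Reactants: 17 2,4,6-tris(benzyloxy)phenol; 18 trichloroethylene
Product: 19 1,3,5-tris(benzyloxy)-2-{[(E)-1,2-dichloroethenyl]oxy}benzene
Conditions: K2CO3, DMF, 70 °C, argon
Reagents that add atoms: none
Why: Base eliminates HCl from trichloroethylene to dichloroacetylene in the flask and the phenoxide adds anti across it (vinylic substitution by elimination–addition), a path that is insensitive to the two ortho substituents of the phenol.

Step 11
Reactants: 19 1,3,5-tris(benzyloxy)-2-{[(E)-1,2-dichloroethenyl]oxy}benzene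
Product: 22 1,3,5-tris(benzyloxy)-2-(ethynyloxy)benzene, via chloroethynyl ether 20 (not isolated), via lithium acetylide 21 (not isolated)
Conditions: n-BuLi (2.3 equiv), THF, −78 to −40 °C; then H2O, −78 °C to rt
Reagents that add atoms: none
Why: The dichlorovinyl ether route to ynol ethers, in which n-BuLi first eliminates HCl to the chloroalkyne and then exchanges chlorine for lithium, and protonation of the acetylide gives the terminal aryl ethynyl ether while the benzyl ethers are untouched at low temperature.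

Step 12
Reactants: 22 1,3,5-tris(benzyloxy)-2-(ethynyloxy)benzene
Product: 23 tributyl{1-[2,4,6-tris(benzyloxy)phenoxy]ethenyl}stannane
Conditions: Bu3SnH, Pd(PPh3)4 (3 mol %), THF, 0 °C to rt
Reagents that add atoms: tributyltin hydride, CCCC[SnH](CCCC)CCCC
Why: Palladium-catalysed syn hydrostannylation of an alkynyl ether delivers tin to the oxygen-bearing carbon and hydrogen to the terminus, as is usual for heteroatom-substituted alkynes, giving the 1,1-disubstituted α-stannyl enol ether.

Step 13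
Reactants: 23 tributyl{1-[2,4,6-tris(benzyloxy)phenoxy]ethenyl}stannane; 13 3-(benzyloxy)-4-{3,5-bis(benzyloxy)-4-[3,4,5-tris(benzyloxy)phenoxy]phenoxy}cyclobut-3-ene-1,2-dione
Product: 25 rac-3-(benzyloxy)-2-{3,5-bis(benzyloxy)-4-[3,4,5-tris(benzyloxy)phenoxy]phenoxy}-4-hydroxy-4-{1-[2,4,6-tris(benzyloxy)phenoxy]ethenyl}cyclobut-2-en-1-one, via vinyllithium 24 (not isolated)
Conditions: n-BuLi, THF, −78 °C; then 13, THF, −78 °C; then sat. aq NH4Cl
Reagents that add atoms: none
Why: Tin–lithium exchange gives the α-aryloxyvinyllithium, which should add 1,2 to the more electrophilic squarate carbonyl, C-2 next to the benzyloxy carbon, because that carbonyl is conjugated through the ring alkene with the weaker aryloxy donor; the new carbinol centre forms as the racemate and needs no control since step 14 removes it.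

Step 14
Reactants: 25 rac-3-(benzyloxy)-2-{3,5-bis(benzyloxy)-4-[3,4,5-tris(benzyloxy)phenoxy]phenoxy}-4-hydroxy-4-{1-[2,4,6-tris(benzyloxy)phenoxy]ethenyl}cyclobut-2-en-1-one
Product: 28 3-(benzyloxy)-2-{3,5-bis(benzyloxy)-4-[3,4,5-tris(benzyloxy)phenoxy]phenoxy}-5-[2,4,6-tris(benzyloxy)phenoxy]benzene-1,4-diol, via dienylketene 26 (not isolated), via cyclohexadienone 27 (not isolated)
Conditions: toluene (degassed), 110 °C, argon
Reagents that add atoms: none
Why: Heating opens the cyclobutenone at the C-1–C-4 bond by a conrotatory four-electron electrocyclic reaction to the (Z)-dienylketene 26, the carbinol hydroxyl turning outward so that the 1-aryloxyvinyl group lies beside the ketene. A disrotatory six-electron electrocyclisation then joins the ketene carbon to the vinyl CH2 (the C-2–C-3 bond of ring B) and closes ring B as the six-membered cyclohexa-2,4-dienone 27, which enolises to hydroquinone 28. The closest known reaction is the thermal ring expansion of squarate-derived 4-alkenyl-4-hydroxy-2,3-dialkoxycyclobutenones to polyoxygenated hydroquinones (Moore rearrangement), with the two aryloxy groups here as spectators. No stereocentre is formed and the carbinol centre of 25 is lost on aromatisation. The step needs outward rotation of the hydroxyl, which its donor character secures, and the right placement of the oxygens, which the constitution of 25 fixes: the C-2 aryloxy group ends up beside the hydroxyl born from the ketene carbon and the C-3 benzyloxy group beside the old carbinol oxygen. The electron-rich enol ether terminus matches the electrophilic ketene carbon, which should favour ring closure over addition of the hydroxyl to the ketene.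

Step 15
Reactants: 28 3-(benzyloxy)-2-{3,5-bis(benzyloxy)-4-[3,4,5-tris(benzyloxy)phenoxy]phenoxy}-5-[2,4,6-tris(benzyloxy)phenoxy]benzene-1,4-diol
Product: 29 3-[3,5-dihydroxy-4-(3,4,5-trihydroxyphenoxy)phenoxy]-6-(2,4,6-trihydroxyphenoxy)benzene-1,2,4-triol
Conditions: H2 (1 atm), Pd/C (10 %), THF–MeOH, rt, then handling under argon
Reagents that add atoms: none
Why: Hydrogenolysis cleaves all nine benzyl aryl ethers while the three diaryl ether bonds are inert, and any quinone formed from 28 by adventitious oxidation is reduced back to the hydroquinone under the same conditions.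

**Compound list**

1 | 3,4,5-tris(benzyloxy)benzaldehyde | O=Cc1cc(OCc2ccccc2)c(OCc2ccccc2)c(OCc2ccccc2)c1 | starting material
2 | 3,4,5-tris(benzyloxy)phenyl formate | O=COc1cc(OCc2ccccc2)c(OCc2ccccc2)c(OCc2ccccc2)c1 | intermediate
3 | 3,4,5-tris(benzyloxy)phenol | Oc1cc(OCc2ccccc2)c(OCc2ccccc2)c(OCc2ccccc2)c1 | intermediate
4 | 4-bromo-3,5-dimethoxybenzaldehyde | COc1cc(C=O)cc(OC)c1Br | starting material
5 | 4-bromo-3,5-dihydroxybenzaldehyde | O=Cc1cc(O)c(Br)c(O)c1 | intermediate
6 | 3,5-bis(benzyloxy)-4-bromobenzaldehyde | O=Cc1cc(OCc2ccccc2)c(Br)c(OCc2ccccc2)c1 | intermediate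
7 | 3,5-bis(benzyloxy)-4-[3,4,5-tris(benzyloxy)phenoxy]benzaldehyde | O=Cc1cc(OCc2ccccc2)c(Oc2cc(OCc3ccccc3)c(OCc3ccccc3)c(OCc3ccccc3)c2)c(OCc2ccccc2)c1 | intermediate
8 | 3,5-bis(benzyloxy)-4-[3,4,5-tris(benzyloxy)phenoxy]phenyl formate | O=COc1cc(OCc2ccccc2)c(Oc2cc(OCc3ccccc3)c(OCc3ccccc3)c(OCc3ccccc3)c2)c(OCc2ccccc2)c1 | intermediate
9 | 3,5-bis(benzyloxy)-4-[3,4,5-tris(benzyloxy)phenoxy]phenol | Oc1cc(OCc2ccccc2)c(Oc2cc(OCc3ccccc3)c(OCc3ccccc3)c(OCc3ccccc3)c2)c(OCc2ccccc2)c1 | intermediate
10 | squaric acid (3,4-dihydroxycyclobut-3-ene-1,2-dione) | O=C1C(O)=C(O)C1=O | starting material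
11 | squaric acid dichloride (3,4-dichlorocyclobut-3-ene-1,2-dione) | O=C1C(Cl)=C(Cl)C1=O | intermediate
12 | 3-(benzyloxy)-4-chlorocyclobut-3-ene-1,2-dione | O=C1C(Cl)=C(OCc2ccccc2)C1=O | intermediate
13 | 3-(benzyloxy)-4-{3,5-bis(benzyloxy)-4-[3,4,5-tris(benzyloxy)phenoxy]phenoxy}cyclobut-3-ene-1,2-dione | O=C1C(=O)C(Oc2cc(OCc3ccccc3)c(Oc3cc(OCc4ccccc4)c(OCc4ccccc4)c(OCc4ccccc4)c3)c(OCc3ccccc3)c2)=C1OCc1ccccc1 | intermediate
14 | 2,4,6-trihydroxybenzaldehyde | O=Cc1c(O)cc(O)cc1O | starting material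
15 | 2,4,6-tris(benzyloxy)benzaldehyde | O=Cc1c(OCc2ccccc2)cc(OCc2ccccc2)cc1OCc1ccccc1 | intermediate
16 | 2,4,6-tris(benzyloxy)phenyl formate | O=COc1c(OCc2ccccc2)cc(OCc2ccccc2)cc1OCc1ccccc1 | intermediate
17 | 2,4,6-tris(benzyloxy)phenol | Oc1c(OCc2ccccc2)cc(OCc2ccccc2)cc1OCc1ccccc1 | intermediate
18 | trichloroethylene | ClC=C(Cl)Cl | starting material
19 | 1,3,5-tris(benzyloxy)-2-{[(E)-1,2-dichloroethenyl]oxy}benzene | Cl/C=C(Cl)\Oc1c(OCc2ccccc2)cc(OCc2ccccc2)cc1OCc1ccccc1 | intermediate
20 | 1,3,5-tris(benzyloxy)-2-[(chloroethynyl)oxy]benzene | ClC#COc1c(OCc2ccccc2)cc(OCc2ccccc2)cc1OCc1ccccc1 | intermediate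
21 | lithium 2-[2,4,6-tris(benzyloxy)phenoxy]ethynide | [Li]C#COc1c(OCc2ccccc2)cc(OCc2ccccc2)cc1OCc1ccccc1 | intermediate
22 | 1,3,5-tris(benzyloxy)-2-(ethynyloxy)benzene | C#COc1c(OCc2ccccc2)cc(OCc2ccccc2)cc1OCc1ccccc1 | intermediate
23 | tributyl{1-[2,4,6-tris(benzyloxy)phenoxy]ethenyl}stannane | C=C(Oc1c(OCc2ccccc2)cc(OCc2ccccc2)cc1OCc1ccccc1)[Sn](CCCC)(CCCC)CCCC | intermediate
24 | {1-[2,4,6-tris(benzyloxy)phenoxy]ethenyl}lithium | [Li]C(=C)Oc1c(OCc2ccccc2)cc(OCc2ccccc2)cc1OCc1ccccc1 | intermediate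
25 | rac-3-(benzyloxy)-2-{3,5-bis(benzyloxy)-4-[3,4,5-tris(benzyloxy)phenoxy]phenoxy}-4-hydroxy-4-{1-[2,4,6-tris(benzyloxy)phenoxy]ethenyl}cyclobut-2-en-1-one (racemate) | O=C1C(Oc2cc(OCc3ccccc3)c(Oc3cc(OCc4ccccc4)c(OCc4ccccc4)c(OCc4ccccc4)c3)c(OCc3ccccc3)c2)=C(OCc2ccccc2)C1(O)C(=C)Oc1c(OCc2ccccc2)cc(OCc2ccccc2)cc1OCc1ccccc1 | intermediate
26 | (3Z)-3-(benzyloxy)-2-{3,5-bis(benzyloxy)-4-[3,4,5-tris(benzyloxy)phenoxy]phenoxy}-4-hydroxy-5-[2,4,6-tris(benzyloxy)phenoxy]hexa-1,3,5-trien-1-one (dienylketene) | O=C=C(Oc1cc(OCc2ccccc2)c(Oc2cc(OCc3ccccc3)c(OCc3ccccc3)c(OCc3ccccc3)c2)c(OCc2ccccc2)c1)/C(OCc1ccccc1)=C(/O)C(=C)Oc1c(OCc2ccccc2)cc(OCc2ccccc2)cc1OCc1ccccc1 | intermediate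
27 | 3-(benzyloxy)-2-{3,5-bis(benzyloxy)-4-[3,4,5-tris(benzyloxy)phenoxy]phenoxy}-4-hydroxy-5-[2,4,6-tris(benzyloxy)phenoxy]cyclohexa-2,4-dien-1-one | O=C1CC(Oc2c(OCc3ccccc3)cc(OCc3ccccc3)cc2OCc2ccccc2)=C(O)C(OCc2ccccc2)=C1Oc1cc(OCc2ccccc2)c(Oc2cc(OCc3ccccc3)c(OCc3ccccc3)c(OCc3ccccc3)c2)c(OCc2ccccc2)c1 | intermediate
28 | 3-(benzyloxy)-2-{3,5-bis(benzyloxy)-4-[3,4,5-tris(benzyloxy)phenoxy]phenoxy}-5-[2,4,6-tris(benzyloxy)phenoxy]benzene-1,4-diol | Oc1c(Oc2c(OCc3ccccc3)cc(OCc3ccccc3)cc2OCc2ccccc2)cc(O)c(Oc2cc(OCc3ccccc3)c(Oc3cc(OCc4ccccc4)c(OCc4ccccc4)c(OCc4ccccc4)c3)c(OCc3ccccc3)c2)c1OCc1ccccc1 | intermediate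
29 | 3-[3,5-dihydroxy-4-(3,4,5-trihydroxyphenoxy)phenoxy]-6-(2,4,6-trihydroxyphenoxy)benzene-1,2,4-triol | Oc1cc(O)c(Oc2cc(O)c(Oc3cc(O)c(Oc4cc(O)c(O)c(O)c4)c(O)c3)c(O)c2O)c(O)c1 | target

**Step count**

Total: 15 steps. Longest linear sequence: 8 steps (steps 8, 9, 10, 11, 12, 13, 14, 15 from 14; equally steps 2, 3, 4, 5, 7, 13, 14, 15 from 4).

**Steps most likely to fail**

Step 13. The two squarate carbonyls differ only in the donor strength of the oxygen group conjugated with each, so the addition may be shared between them and give a regioisomeric carbinol that would lead to the wrong ring B pattern. The fallback removes the choice. It sets out from 11, which is treated with two equivalents of 9 (i-Pr2NEt, CH2Cl2, 0 °C) to give the symmetric 3,4-bis{3,5-bis(benzyloxy)-4-[3,4,5-tris(benzyloxy)phenoxy]phenoxy}cyclobut-3-ene-1,2-dione F1. Vinyllithium 24, made as in step 13, can add to either carbonyl of this diester with the same result and should give rac-2,3-bis{3,5-bis(benzyloxy)-4-[3,4,5-tris(benzyloxy)phenoxy]phenoxy}-4-hydroxy-4-{1-[2,4,6-tris(benzyloxy)phenoxy]ethenyl}cyclobut-2-en-1-one F2. In this adduct the aryloxy group on C-3 is a vinylogous aryl ester, while the one on C-2 sits on the α-carbon and cannot be displaced. Addition–elimination with BnOH and catalytic Et3N and DMAP (THF, 0 °C) should therefore exchange only the C-3 group. This comes back to the route at 25 and returns one equivalent of 9 for reuse.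

Step 14. The hydroxyl may rotate inward on ring opening and then add to the ketene, which would give a furanone instead of ring B, and the free hydroquinone may be lost by oxidation during isolation. The fallback sets out from 25 and changes the group that steers the ring opening. Silylation (TMSCl, Et3N, DMAP cat., CH2Cl2, 0 °C) should give the trimethylsilyl ether of 25, F3. A silyloxy group is a reliable outward-rotating donor and cannot add to the ketene. Heating in toluene at 110 °C should then give the mono-trimethylsilyl ether of 28, F4, silylated on the oxygen next to the ring A ether, by the same electrocyclic sequence known for 4-silyloxy-4-alkenylcyclobutenones. Methanolysis (K2CO3, MeOH, rt) comes back to the route at 28.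

Step 4. Oxidative addition at a bromide flanked by two ortho benzyloxy groups may be slow, so that reduction of the C–Br bond or oxidation of the electron-rich phenoxide wins. The fallback reverses the polarity of the coupling. It sets out from 1, in which the 4-benzyl ether, flanked by two alkoxy groups and para to the formyl group, should be cleaved selectively by MgBr2·OEt2 (toluene–Et2O, reflux) to 3,5-bis(benzyloxy)-4-hydroxybenzaldehyde F5. This is the counterpart of the selective 4-O-demethylation of 3,4,5-trimethoxybenzaldehyde. Chan–Lam coupling of this hindered phenol with commercial [3,4,5-tris(benzyloxy)phenyl]boronic acid (Cu(OAc)2, pyridine, 4 Å molecular sieves, CH2Cl2, air, rt; divalent copper transfers the aryl group from boron) tolerates two ortho substituents on the phenol and comes back to the route at 7.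

**Further compounds**

F1 | step 13 | 3,4-bis{3,5-bis(benzyloxy)-4-[3,4,5-tris(benzyloxy)phenoxy]phenoxy}cyclobut-3-ene-1,2-dione | O=C1C(=O)C(Oc2cc(OCc3ccccc3)c(Oc3cc(OCc4ccccc4)c(OCc4ccccc4)c(OCc4ccccc4)c3)c(OCc3ccccc3)c2)=C1Oc1cc(OCc2ccccc2)c(Oc2cc(OCc3ccccc3)c(OCc3ccccc3)c(OCc3ccccc3)c2)c(OCc2ccccc2)c1
F2 | step 13 | rac-2,3-bis{3,5-bis(benzyloxy)-4-[3,4,5-tris(benzyloxy)phenoxy]phenoxy}-4-hydroxy-4-{1-[2,4,6-tris(benzyloxy)phenoxy]ethenyl}cyclobut-2-en-1-one | O=C1C(Oc2cc(OCc3ccccc3)c(Oc3cc(OCc4ccccc4)c(OCc4ccccc4)c(OCc4ccccc4)c3)c(OCc3ccccc3)c2)=C(Oc2cc(OCc3ccccc3)c(Oc3cc(OCc4ccccc4)c(OCc4ccccc4)c(OCc4ccccc4)c3)c(OCc3ccccc3)c2)C1(O)C(=C)Oc1c(OCc2ccccc2)cc(OCc2ccccc2)cc1OCc1ccccc1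
F3 | step 14 | rac-3-(benzyloxy)-2-{3,5-bis(benzyloxy)-4-[3,4,5-tris(benzyloxy)phenoxy]phenoxy}-4-{1-[2,4,6-tris(benzyloxy)phenoxy]ethenyl}-4-[(trimethylsilyl)oxy]cyclobut-2-en-1-one | C[Si](C)(C)OC1(C(=C)Oc2c(OCc3ccccc3)cc(OCc3ccccc3)cc2OCc2ccccc2)C(=O)C(Oc2cc(OCc3ccccc3)c(Oc3cc(OCc4ccccc4)c(OCc4ccccc4)c(OCc4ccccc4)c3)c(OCc3ccccc3)c2)=C1OCc1ccccc1
F4 | step 14 | 3-(benzyloxy)-4-{3,5-bis(benzyloxy)-4-[3,4,5-tris(benzyloxy)phenoxy]phenoxy}-6-[2,4,6-tris(benzyloxy)phenoxy]-2-... mono-trimethylsilyl ether of 28 (silyl on the oxygen next to the ring A ether) | C[Si](C)(C)Oc1c(Oc2c(OCc3ccccc3)cc(OCc3ccccc3)cc2OCc2ccccc2)cc(O)c(Oc2cc(OCc3ccccc3)c(Oc3cc(OCc4ccccc4)c(OCc4ccccc4)c(OCc4ccccc4)c3)c(OCc3ccccc3)c2)c1OCc1ccccc1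
F5 | step 4 | 3,5-bis(benzyloxy)-4-hydroxybenzaldehyde | O=Cc1cc(OCc2ccccc2)c(O)c(OCc2ccccc2)c1
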